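**Retrosynthetic overview**
1. Target 22 ⇐ O-methylation of 2-hydroxy-1,4-naphthoquinone 21 ⇐ base/O2 autoxidation of 8-aryl-6-methoxy-1-tetralone 19; the ketone position fixes oxygen at C1, C2 and C4.
2. Tetralone 19 ⇐ Dieckmann closure and decarboxylation of diester 16 ⇐ benzylic allylation, hydroboration and oxidation of toluate 9.
3. Toluate 9 (ester already between aryl and methyl, OMe para to it) ⇐ I2/MeOH aromatization of the aryl Hagemann ester 8.
4. 8 ⇐ ketol 5 ⇐ Knoevenagel condensation of veratraldehyde 1 with methyl acetoacetate 2, intermolecular Michael addition of a second 2 to the arylidene acetoacetate (key C–C bond), then aldol ring closure.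
5. Ring order: central benzenoid ring first (built as a cyclohexenone, then aromatized), then the future quinone ring (as a cyclohexanone, then oxidized); the dimethoxyphenyl ring is bought.

Assumption: the target has no stereocentre and its biaryl axis rotates freely, so the achiral compound is the "single enantiomer"; intermediates with stereocentres (4–8, 17, 18) are racemic, are drawn without stereodescriptors, and lose those centres before 9 or 19.

**Route**

Step 1
Reactants: 1 3,4-dimethoxybenzaldehyde (veratraldehyde); 2 methyl acetoacetate (2 equiv)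
Product: 5 racemic dimethyl 2-(3,4-dimethoxyphenyl)-4-hydroxy-4-methyl-6-oxocyclohexane-1,3-dicarboxylate, via arylidene acetoacetate 3 (not isolated), via acyclic bis-acetoacetate 4 (not isolated)
Conditions: piperidine (0.1 equiv), MeOH, rt, 48–72 h; product crystallizes
Reagents that add atoms: none
Why: Knoevenagel condensation gives the doubly activated alkene 3, a second acetoacetate adds to it in an intermolecular Michael addition, and the 1,5-diketone 4 closes by intramolecular aldol addition; the four new stereocentres form as a racemate under thermodynamic control and are all erased by step 3.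

Step 2
Reactants: 5 racemic ketol diester
Product: 8 racemic methyl 6-(3,4-dimethoxyphenyl)-2-methyl-4-oxocyclohex-2-ene-1-carboxylate, via enone diester 6 (not isolated), via β-keto acid 7 (not isolated)
Conditions: AcOH/H2O (10:1), H2SO4 (cat.), reflux, 1–2 h, stopped when 6 is consumed
Reagents that add atoms: none
Why: Acid-catalysed dehydration to the conjugated enone, then hydrolysis and decarboxylation of the β-keto ester, which reacts much faster than the hindered vinylogous ester at C1, give the aryl Hagemann ester; no stereocentre is created and the two that remain are irrelevant.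

Step 3
Reactants: 8 aryl Hagemann ester
Product: 9 methyl 2-(3,4-dimethoxyphenyl)-4-methoxy-6-methylbenzoate
Conditions: I2 (2 equiv), MeOH, reflux, 2–4 h; aq. Na2S2O3 work-up
Reagents that add atoms: methanol, CO
Why: Iodine–methanol oxidative aromatization of a Hagemann ester (dienol ether formation, iodination, loss of HI) gives the para-methoxybenzoate with the ester locked between the aryl and methyl groups; no stereocentre remains.

Step 4
Reactants: 9 toluate
Product: 11 methyl 2-(but-3-en-1-yl)-6-(3,4-dimethoxyphenyl)-4-methoxybenzoate, via benzylic lithium species 10 (not isolated)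
Conditions: LiN(iPr)2 (1.2 equiv), THF, −78 °C, 30 min; allyl bromide (1.3 equiv), −78 °C to rt
Reagents that add atoms: allyl bromide, C=CCBr
Why: Lateral lithiation of the ortho-toluate, whose doubly ortho-substituted ester resists self-condensation, followed by SN2 alkylation of the benzylic anion.

Step 5
Reactants: 11 butenyl benzoate
Product: 13 methyl 2-(3,4-dimethoxyphenyl)-6-(4-hydroxybutyl)-4-methoxybenzoate, via B-alkyl-9-BBN adduct 12 (not isolated)
Conditions: 9-BBN (1.5 equiv), THF, 0 °C to rt; then NaOH (3 M aq.), H2O2 (30%), 0 °C to rt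
Reagents that add atoms: hydrogen peroxide, OO
Why: Anti-Markovnikov hydroboration of the terminal alkene and oxidative C–B cleavage give the primary alcohol, while the hindered benzoate is inert to 9-BBN and to brief cold alkaline peroxide.

Step 6
Reactants: 13 primary alcohol
Product: 15 4-[3-(3,4-dimethoxyphenyl)-5-methoxy-2-(methoxycarbonyl)phenyl]butanoic acid, via aldehyde 14 (not isolated)
Conditions: TEMPO (0.2 equiv), PhI(OAc)2 (2.2 equiv), MeCN/H2O (1:1), rt
Reagents that add atoms: water, O
Why: Oxoammonium-mediated (TEMPO/PhI(OAc)2) oxidation takes the primary alcohol through the aldehyde hydrate to the acid without attacking the electron-rich arenes.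

Step 7
Reactants: 15 acid
Product: 16 methyl 2-(3,4-dimethoxyphenyl)-4-methoxy-6-(4-methoxy-4-oxobutyl)benzoate
Conditions: MeOH, H2SO4 (cat.), reflux
Reagents that add atoms: methanol, CO
Why: Fischer esterification of the unhindered aliphatic acid; the ring ester is already a methyl ester, so exchange there changes nothing.

Step 8
Reactants: 16 diester
Product: 17 racemic methyl 8-(3,4-dimethoxyphenyl)-6-methoxy-1-oxo-1,2,3,4-tetrahydronaphthalene-2-carboxylate
Conditions: KOtBu (2.2 equiv), THF, 0 °C to rt; then HCl (1 M aq.)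
Reagents that add atoms: none
Why: Dieckmann (intramolecular Claisen) condensation of the aliphatic ester enolate onto the benzoate closes the six-membered ring and is driven by deprotonation of the β-keto ester; the C2 centre is racemic and enolized and is removed in step 9.

Step 9
Reactants: 17 β-keto ester
Product: 19 8-(3,4-dimethoxyphenyl)-6-methoxy-3,4-dihydronaphthalen-1(2H)-one, via β-keto acid 18 (not isolated)
Conditions: AcOH/HCl (6 M aq.) 1:1, reflux, 3 h
Reagents that add atoms: none
Why: Acid hydrolysis of the β-keto ester and thermal decarboxylation of the β-keto acid give the 1-tetralone, with aryl methyl ethers stable to HCl/AcOH.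

Step 10
Reactants: 19 tetralone
Product: 21 8-(3,4-dimethoxyphenyl)-2-hydroxy-6-methoxynaphthalene-1,4-dione, via 1,2-dione 20 (not isolated)
Conditions: O2 (1 atm), KOtBu (4 equiv), t-BuOH, 25 °C; then HCl (2 M aq.)
Reagents that add atoms: dioxygen, O=O
Why: Base-mediated autoxidation of a 1-tetralone oxygenates the enolate at C2 to the 1,2-dione and then its extended enolate at benzylic C4, so the hydroxyl ends up next to the carbonyl that is peri to the aryl group.

Step 11
Reactants: 21 hydroxyquinone
Product: 22 8-(3,4-dimethoxyphenyl)-2,6-dimethoxynaphthalene-1,4-dione (target)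
Conditions: MeOH, HCl (conc., cat.), reflux
Reagents that add atoms: methanol, CO
Why: Acid-catalysed Fischer-type etherification of the vinylogous acid with methanol gives the thermodynamically preferred 2-methoxy-1,4-quinone rather than the 4-methoxy-1,2-quinone.

**Compound list**
1 | 3,4-dimethoxybenzaldehyde (veratraldehyde) | COc1ccc(C=O)cc1OC | starting material
2 | methyl acetoacetate (methyl 3-oxobutanoate) | COC(=O)CC(C)=O | starting material
3 | methyl 2-[(3,4-dimethoxyphenyl)methylidene]-3-oxobutanoate (E/Z mixture, formed in situ) | COC(=O)C(=Cc1ccc(OC)c(OC)c1)C(C)=O | intermediate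
4 | dimethyl 2,4-diacetyl-3-(3,4-dimethoxyphenyl)pentanedioate (racemic diastereomer mixture, formed in situ) | COC(=O)C(C(C)=O)C(c1ccc(OC)c(OC)c1)C(C(C)=O)C(=O)OC | intermediate
5 | dimethyl 2-(3,4-dimethoxyphenyl)-4-hydroxy-4-methyl-6-oxocyclohexane-1,3-dicarboxylate (racemic, relative configuration not assigned) | COC(=O)C1C(c2ccc(OC)c(OC)c2)C(C(=O)OC)C(C)(O)CC1=O | intermediate
6 | dimethyl 2-(3,4-dimethoxyphenyl)-6-methyl-4-oxocyclohex-5-ene-1,3-dicarboxylate (racemic, formed in situ) | COC(=O)C1C(c2ccc(OC)c(OC)c2)C(C(=O)OC)C(=O)C=C1C | intermediate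
7 | 2-(3,4-dimethoxyphenyl)-3-(methoxycarbonyl)-4-methyl-6-oxocyclohex-4-ene-1-carboxylic acid (racemic, formed in situ) | OC(=O)C1C(c2ccc(OC)c(OC)c2)C(C(=O)OC)C(C)=CC1=O | intermediate
8 | methyl 6-(3,4-dimethoxyphenyl)-2-methyl-4-oxocyclohex-2-ene-1-carboxylate (racemic, trans expected to predominate) | COC(=O)C1C(c2ccc(OC)c(OC)c2)CC(=O)C=C1C | intermediate
9 | methyl 2-(3,4-dimethoxyphenyl)-4-methoxy-6-methylbenzoate | COC(=O)c1c(C)cc(OC)cc1-c1ccc(OC)c(OC)c1 | intermediate
10 | methyl 2-(3,4-dimethoxyphenyl)-6-(lithiomethyl)-4-methoxybenzoate (formed in situ) | [Li]Cc1cc(OC)cc(-c2ccc(OC)c(OC)c2)c1C(=O)OC | intermediate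
11 | methyl 2-(but-3-en-1-yl)-6-(3,4-dimethoxyphenyl)-4-methoxybenzoate | COC(=O)c1c(CCC=C)cc(OC)cc1-c1ccc(OC)c(OC)c1 | intermediate
12 | methyl 2-[4-(9-borabicyclo[3.3.1]nonan-9-yl)butyl]-6-(3,4-dimethoxyphenyl)-4-methoxybenzoate (formed in situ) | COC(=O)c1c(CCCCB2C3CCCC2CCC3)cc(OC)cc1-c1ccc(OC)c(OC)c1 | intermediate
13 | methyl 2-(3,4-dimethoxyphenyl)-6-(4-hydroxybutyl)-4-methoxybenzoate | COC(=O)c1c(CCCCO)cc(OC)cc1-c1ccc(OC)c(OC)c1 | intermediate
14 | methyl 2-(3,4-dimethoxyphenyl)-4-methoxy-6-(4-oxobutyl)benzoate (formed in situ) | COC(=O)c1c(CCCC=O)cc(OC)cc1-c1ccc(OC)c(OC)c1 | intermediate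
15 | 4-[3-(3,4-dimethoxyphenyl)-5-methoxy-2-(methoxycarbonyl)phenyl]butanoic acid | COC(=O)c1c(CCCC(=O)O)cc(OC)cc1-c1ccc(OC)c(OC)c1 | intermediate
16 | methyl 2-(3,4-dimethoxyphenyl)-4-methoxy-6-(4-methoxy-4-oxobutyl)benzoate | COC(=O)CCCc1cc(OC)cc(-c2ccc(OC)c(OC)c2)c1C(=O)OC | intermediate
17 | methyl 8-(3,4-dimethoxyphenyl)-6-methoxy-1-oxo-1,2,3,4-tetrahydronaphthalene-2-carboxylate (racemic, keto/enol mixture) | COC(=O)C1CCc2cc(OC)cc(-c3ccc(OC)c(OC)c3)c2C1=O | intermediate
18 | 8-(3,4-dimethoxyphenyl)-6-methoxy-1-oxo-1,2,3,4-tetrahydronaphthalene-2-carboxylic acid (racemic, formed in situ) | OC(=O)C1CCc2cc(OC)cc(-c3ccc(OC)c(OC)c3)c2C1=O | intermediate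
19 | 8-(3,4-dimethoxyphenyl)-6-methoxy-3,4-dihydronaphthalen-1(2H)-one | COc1cc2c(c(-c3ccc(OC)c(OC)c3)c1)C(=O)CCC2 | intermediate
20 | 8-(3,4-dimethoxyphenyl)-6-methoxy-3,4-dihydronaphthalene-1,2-dione (formed in situ) | COc1cc2c(c(-c3ccc(OC)c(OC)c3)c1)C(=O)C(=O)CC2 | intermediate
21 | 8-(3,4-dimethoxyphenyl)-2-hydroxy-6-methoxynaphthalene-1,4-dione | OC1=CC(=O)c2cc(OC)cc(-c3ccc(OC)c(OC)c3)c2C1=O | intermediate
22 | 8-(3,4-dimethoxyphenyl)-2,6-dimethoxynaphthalene-1,4-dione (achiral) | COC1=CC(=O)c2cc(OC)cc(-c3ccc(OC)c(OC)c3)c2C1=O | target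

**Totals**
Total steps: 11. Longest linear sequence: 11 (fully linear from 1).

**Three steps most likely to fail, each with a fallback**

Step 2 (selective loss of only one ester). Prolonged heating can also hydrolyse and decarboxylate the vinylogous ester, giving the ester-free enone. The fallback sets out from 1 and comes back at 9, and fixes the ester by construction instead of by selective decarboxylation. Claisen–Schmidt aldol condensation of 1 with acetone (aq. NaOH, rt) gives (E)-4-(3,4-dimethoxyphenyl)but-3-en-2-one F1. Intermolecular Michael addition of dimethyl malonate (NaOMe, MeOH) gives dimethyl 2-[1-(3,4-dimethoxyphenyl)-3-oxobutyl]propanedioate F2, which at reflux in the same flask undergoes Claisen cyclization to racemic methyl 2-(3,4-dimethoxyphenyl)-4,6-dioxocyclohexane-1-carboxylate F3. Dehydrogenation with DDQ in refluxing dioxane gives methyl 2-(3,4-dimethoxyphenyl)-4,6-dihydroxybenzoate F4. MeI (1.05 equiv) with K2CO3 in acetone methylates only the non-chelated hydroxyl para to the ester, giving methyl 2-(3,4-dimethoxyphenyl)-6-hydroxy-4-methoxybenzoate F5. Tf2O and pyridine in CH2Cl2 give methyl 2-(3,4-dimethoxyphenyl)-4-methoxy-6-(trifluoromethanesulfonyloxy)benzoate F6. Suzuki methylation with trimethylboroxine, the zerovalent palladium complex Pd(PPh3)4 and K2CO3 in dioxane at 100 °C then delivers 9.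

Step 8 (Dieckmann closure onto a benzoate flanked by an aryl group and the tether). The reversible enolate attack may be slow and lose to intermolecular Claisen condensation. The fallback sets out from 11 and comes back at 19, replacing the enolate by an irreversible alkyllithium acylation and bypassing steps 5–9. Oxidative cleavage of the alkene of 11 (OsO4 cat., NaIO4, 2,6-lutidine, dioxane/H2O) gives methyl 2-(3,4-dimethoxyphenyl)-4-methoxy-6-(3-oxopropyl)benzoate F7. NaBH4 in MeOH at 0 °C gives methyl 2-(3,4-dimethoxyphenyl)-6-(3-hydroxypropyl)-4-methoxybenzoate F8. Appel iodination (I2, PPh3, imidazole, CH2Cl2) gives methyl 2-(3,4-dimethoxyphenyl)-6-(3-iodopropyl)-4-methoxybenzoate F9. Iodine–lithium exchange with t-BuLi (2.1 equiv, THF/Et2O, −100 to −78 °C) gives methyl 2-(3,4-dimethoxyphenyl)-6-(3-lithiopropyl)-4-methoxybenzoate F10, which closes onto the neighbouring ester at once and gives tetralone 19 after aqueous quench.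

Step 10 (autoxidation). The hydroxyquinone can be over-oxidized with ring cleavage, or the reaction can stall at the dione. The fallback sets out from 19 and comes back at 21, introducing the C2 and C4 oxygens in separate, non-aerobic operations. SeO2 in dioxane/AcOH at reflux oxidizes and dehydrogenates 19 to 8-(3,4-dimethoxyphenyl)-6-methoxynaphthalene-1,2-dione F11. Thiele–Winter acetoxylation (Ac2O, H2SO4 cat., rt) adds acetate at C4 and gives 8-(3,4-dimethoxyphenyl)-6-methoxynaphthalene-1,2,4-triyl triacetate F12. Methanolysis with NaOMe in MeOH gives 8-(3,4-dimethoxyphenyl)-6-methoxynaphthalene-1,2,4-triol F13, which air oxidizes in the same flask to 21 after acidification.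

**Further compounds**
F1 | step 2 | (E)-4-(3,4-dimethoxyphenyl)but-3-en-2-one | CC(=O)/C=C/c1ccc(OC)c(OC)c1
F2 | step 2 | dimethyl 2-[1-(3,4-dimethoxyphenyl)-3-oxobutyl]propanedioate (racemic) | COC(=O)C(C(=O)OC)C(CC(C)=O)c1ccc(OC)c(OC)c1
F3 | step 2 | methyl 2-(3,4-dimethoxyphenyl)-4,6-dioxocyclohexane-1-carboxylate (racemic, enolized) | COC(=O)C1C(c2ccc(OC)c(OC)c2)CC(=O)CC1=O
F4 | step 2 | methyl 2-(3,4-dimethoxyphenyl)-4,6-dihydroxybenzoate | COC(=O)c1c(O)cc(O)cc1-c1ccc(OC)c(OC)c1
F5 | step 2 | methyl 2-(3,4-dimethoxyphenyl)-6-hydroxy-4-methoxybenzoate | COC(=O)c1c(O)cc(OC)cc1-c1ccc(OC)c(OC)c1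
F6 | step 2 | methyl 2-(3,4-dimethoxyphenyl)-4-methoxy-6-(trifluoromethanesulfonyloxy)benzoate | COC(=O)c1c(OS(=O)(=O)C(F)(F)F)cc(OC)cc1-c1ccc(OC)c(OC)c1
F7 | step 8 | methyl 2-(3,4-dimethoxyphenyl)-4-methoxy-6-(3-oxopropyl)benzoate | COC(=O)c1c(CCC=O)cc(OC)cc1-c1ccc(OC)c(OC)c1
F8 | step 8 | methyl 2-(3,4-dimethoxyphenyl)-6-(3-hydroxypropyl)-4-methoxybenzoate | COC(=O)c1c(CCCO)cc(OC)cc1-c1ccc(OC)c(OC)c1
F9 | step 8 | methyl 2-(3,4-dimethoxyphenyl)-6-(3-iodopropyl)-4-methoxybenzoate | COC(=O)c1c(CCCI)cc(OC)cc1-c1ccc(OC)c(OC)c1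
F10 | step 8 | methyl 2-(3,4-dimethoxyphenyl)-6-(3-lithiopropyl)-4-methoxybenzoate | [Li]CCCc1cc(OC)cc(-c2ccc(OC)c(OC)c2)c1C(=O)OC
F11 | step 10 | 8-(3,4-dimethoxyphenyl)-6-methoxynaphthalene-1,2-dione | O=C1C(=O)C=Cc2cc(OC)cc(-c3ccc(OC)c(OC)c3)c21
F12 | step 10 | 8-(3,4-dimethoxyphenyl)-6-methoxynaphthalene-1,2,4-triyl triacetate | CC(=O)Oc1cc(OC(C)=O)c2cc(OC)cc(-c3ccc(OC)c(OC)c3)c2c1OC(C)=O
F13 | step 10 | 8-(3,4-dimethoxyphenyl)-6-methoxynaphthalene-1,2,4-triol | Oc1cc(O)c2cc(OC)cc(-c3ccc(OC)c(OC)c3)c2c1O
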